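**The budget.** Count the partner before watching the clock: that was my order for this flask, where a solid substrate dissolves as starting material, opens to the open intermediate, and couples with the second intermediate that the partner yields.

solid substrate 0.050 M; partner 1.50 equiv; time 30 min

    starting material ⇌ open intermediate (K1 = 19, k1 = 0.0057 /s)
    solid substrate ⇌ starting material, rate k2*(cs2 - [starting material]) while solid is left; crystals form when [starting material] > cs2 (cs2 = 24 mM, k2 = 0.0018 /s)
    open intermediate + second intermediate → target (k3 = 0.025 /M/s)
    partner → second intermediate (k4 = 8.6 × 10⁻⁴ /s)
    2 second intermediate → homo product (k5 = 0.0026 /M/s)

- birch: doubling the solubility in step 2, all else as stated
- alder: doubling the dissolution coefficient of step 2, all else as stated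
- elm: doubling the amount of partner, all else as stated

- two of one species on the left: rate k times its square, two consumed each time
- given per volume of solution although it is solid: solid substrate
- at the start none of the solid substrate is in solution
- run time (flask): 30 min

- amount of target at 30 min, in percent of the solid substrate charged
- the change that raises the amount of target at 30 min, in percent of the solid substrate charged most ("none" if none brings more than 2 percentage points) (birch / alder / elm / none)
- amount of target at 30 min, in percent of the solid substrate charged, after alder

**Rule of thumb.** I took the bench view that 1.50 equiv of partner makes the solid substrate the limiting reagent, so the end state should hold the whole charge as target and leave a surplus of 0.500 of the charge.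

**The border.** Each turn to homo product burns two of second intermediate, so I defined the waste ratio, the second intermediate lost per coupling while it and the open intermediate stand at equal fractions of the charge, as 0.208. The surplus is larger than that, and dividing the two put the border at 2.40: the budget holds while second intermediate, averaged over the couplings, stays below that multiple of open intermediate. The budget gave me an end but no figure for 30 min. I noted that the partner's half-life by step 4 alone, 13 min, is shorter than that time, and I committed to no number.

**The forecast.** The forecast, unlike my reckoning, gave numbers: 45%, elm as the best change and 55% after alder, holding that “the run is still incomplete at 30 min”.

**At rest?** The simulation gave 45.2%, elm best at 20 percentage points against birch at 9.7 points and alder at 8.3 points, and 53.6% after alder, each within the forecast's tolerance. This flask was not at rest at 30 min: 49.8% stood as open intermediate, and ten times the time added 54 points of target, reaching 99.1%. Waste per coupling by then was 0.401, or 1.93 waste ratios, lower than the border. The same flask read at 80 min, with target at 87.6%, had spent 1.58 waste ratios. At 300 min, open intermediate stood at 0.809% and second intermediate at 11.1% of the charge.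

The numbers of this flask are made up.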